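The route disconnects the aryl ketone bond C4–C4a of ring C. An intramolecular Friedel–Crafts acylation closes the pyranone ring and installs the C4 carbonyl in one operation. It exploits ring A: the ether carbon C8a carries two equivalent ortho carbons (future C4a and C8), because O1 and the C6 methoxy lie on a local mirror plane, and each is ortho/ortho/para to three oxygens (O1, O5, O7). Acylation should therefore run at 0 °C without base or Lewis acid, so the acidic C3–H stereocentre, set beforehand as R by auxiliary-controlled aryloxymethylation, should survive. The precursor is an open-chain (R)-3-aryloxy-2-arylpropanoic acid with three benzyl-protected phenols.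

Key step: step 12

Remark: C3 of the target is read as R (CIP order C4 > C2 > aryl > H); compounds 1, 5 and 8 are taken as commercial.

Step 1
Reactants: 1 3-hydroxy-4,5-dimethoxybenzaldehyde
Product: 2 3-(benzyloxy)-4,5-dimethoxybenzaldehyde
Conditions: BnBr, K2CO3, DMF, 60 °C
Reagents that add atoms: benzyl bromide, BrCc1ccccc1
Why: Williamson ether synthesis on the only acidic OH, masking the ring B phenol as an ether that is removed by hydrogenolysis at the end.

Step 2
Reactants: 2 3-(benzyloxy)-4,5-dimethoxybenzaldehyde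
Product: 3 [3-(benzyloxy)-4,5-dimethoxyphenyl]acetonitrile
Conditions: TosMIC, t-BuOK, DME, −30 °C; then MeOH, reflux
Reagents that add atoms: TosMIC (4-toluenesulfonylmethyl isocyanide), [C-]#[N+]CS(=O)(=O)c1ccc(C)cc1
Why: van Leusen reductive cyanation, in which the TosMIC anion adds to the aldehyde and methanolysis with loss of sulfinate and formate should leave the one-carbon-homologated nitrile whose carbon becomes C4.

Step 3
Reactants: 3 [3-(benzyloxy)-4,5-dimethoxyphenyl]acetonitrile
Product: 4 [3-(benzyloxy)-4,5-dimethoxyphenyl]acetic acid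
Conditions: KOH, EtOH–H2O, reflux; then aq. HCl
Reagents that add atoms: water, O
Why: basic nitrile hydrolysis, to which benzyl and methyl aryl ethers are inert.

Step 4
Reactants: 4 [3-(benzyloxy)-4,5-dimethoxyphenyl]acetic acid, 5 (4S)-4-benzyl-1,3-oxazolidin-2-one
Product: 7 (4S)-4-benzyl-3-{[3-(benzyloxy)-4,5-dimethoxyphenyl]acetyl}-1,3-oxazolidin-2-one, via mixed pivalic anhydride 6 (not isolated)
Conditions: t-BuCOCl, Et3N, THF, −20 °C; then LiCl, 5, rt
Reagents that add atoms: none
Why: N-acylation of the oxazolidinone through the mixed anhydride, which should be attacked at the less hindered arylacetyl carbonyl.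

Step 5
Reactants: 8 methyl 3,5-dihydroxy-4-methoxybenzoate
Product: 9 methyl 3,5-bis(benzyloxy)-4-methoxybenzoate
Conditions: BnBr, K2CO3, DMF, 60 °C
Reagents that add atoms: benzyl bromide, BrCc1ccccc1
Why: double Williamson benzylation of the two equivalent phenols that become the C5 and C7 hydroxyls.

Step 6
Reactants: 9 methyl 3,5-bis(benzyloxy)-4-methoxybenzoate
Product: 10 [3,5-bis(benzyloxy)-4-methoxyphenyl]methanol
Conditions: LiAlH4, THF, 0 °C
Reagents that add atoms: none
Why: hydride reduction of the ester to the benzylic alcohol, with the aryl ethers untouched.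

Step 7
Reactants: 10 [3,5-bis(benzyloxy)-4-methoxyphenyl]methanol
Product: 11 3,5-bis(benzyloxy)-4-methoxybenzaldehyde
Conditions: MnO2, CH2Cl2, rt
Reagents that add atoms: none
Why: selective benzylic alcohol oxidation with MnO2, which stops at the aldehyde.

Step 8
Reactants: 11 3,5-bis(benzyloxy)-4-methoxybenzaldehyde
Product: 13 3,5-bis(benzyloxy)-4-methoxyphenol, via aryl formate 12 (not isolated)
Conditions: mCPBA, CH2Cl2, 0 °C to rt; then KOH, MeOH–H2O, rt; aq. HCl
Reagents that add atoms: mCPBA (3-chloroperoxybenzoic acid), OOC(=O)c1cccc(Cl)c1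
Why: Dakin-type Baeyer–Villiger oxidation, in which the electron-rich aryl group should migrate in preference to hydrogen and saponification of the formate releases the phenol whose oxygen becomes O1.

Step 9
Reactants: 13 3,5-bis(benzyloxy)-4-methoxyphenol
Product: 14 [3,5-bis(benzyloxy)-4-methoxyphenoxy]methyl 2,2-dimethylpropanoate
Conditions: ClCH2OCOt-Bu, K2CO3, NaI (cat.), DMF, rt
Reagents that add atoms: chloromethyl pivalate, CC(C)(C)C(=O)OCCl
Why: Williamson O-alkylation of the phenoxide at the CH2 of the hindered pivalate, giving a stable acyloxymethyl aryl ether that carries the future C2 as a latent oxocarbenium carbon.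

Step 10
Reactants: 7 (4S)-4-benzyl-3-{[3-(benzyloxy)-4,5-dimethoxyphenyl]acetyl}-1,3-oxazolidin-2-one, 14 [3,5-bis(benzyloxy)-4-methoxyphenoxy]methyl 2,2-dimethylpropanoate
Product: 16 (4S)-4-benzyl-3-{(2R)-3-[3,5-bis(benzyloxy)-4-methoxyphenoxy]-2-[3-(benzyloxy)-4,5-dimethoxyphenyl]propanoyl}-1,3-oxazolidin-2-one, via chlorotitanium enolate 15 (not isolated)
Conditions: TiCl4, i-Pr2NEt, CH2Cl2, 0 °C; then 14, TiCl4, 0 °C
Reagents that add atoms: none
Why: Evans alkylation of the chelated chlorotitanium (Z)-enolate with an oxocarbenium-type electrophile: TiCl4 should ionise the acyloxymethyl ether 14 as it activates benzyl chloromethyl ether or s-trioxane, the enolate carbon should attack the CH2 from the face opposite the C4 benzyl group of the auxiliary and so set C3 as R, and because the intact CH2–OAr unit arrives as an electrophile no hydroxyl next to the acidic α-aryl C–H has to be activated.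

Step 11
Reactants: 16 (4S)-4-benzyl-3-{(2R)-3-[3,5-bis(benzyloxy)-4-methoxyphenoxy]-2-[3-(benzyloxy)-4,5-dimethoxyphenyl]propanoyl}-1,3-oxazolidin-2-one
Product: 18 (2R)-3-[3,5-bis(benzyloxy)-4-methoxyphenoxy]-2-[3-(benzyloxy)-4,5-dimethoxyphenyl]propanoic acid, via peroxy acid 17 (not isolated)
Conditions: LiOH, H2O2, THF–H2O, 0 °C; then Na2SO3; aq. HCl
Reagents that add atoms: hydrogen peroxide, OO
Why: hydroperoxide cleavage of the N-acyloxazolidinone at the exocyclic carbonyl, where the weakly basic nucleophile and A(1,3) strain in the imide should prevent deprotonation at C3 and hence epimerisation or β-elimination of the aryloxide.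

Step 12
Reactants: 18 (2R)-3-[3,5-bis(benzyloxy)-4-methoxyphenoxy]-2-[3-(benzyloxy)-4,5-dimethoxyphenyl]propanoic acid
Product: 20 (3R)-5,7-bis(benzyloxy)-3-[3-(benzyloxy)-4,5-dimethoxyphenyl]-6-methoxychroman-4-one, via mixed trifluoroacetic anhydride 19 (not isolated)
Conditions: (CF3CO)2O, CH2Cl2, 0 °C
Reagents that add atoms: none
Why: Friedel–Crafts acylation: the anhydride converts the acid into the mixed trifluoroacetic anhydride 19, whose acyl carbon (future C4) is attacked by a ring A carbon ortho to the ether oxygen (future C4a), and rearomatisation with loss of CF3CO2H gives the aryl ketone. The closest known reaction type is the intramolecular Friedel–Crafts cyclisation of 3-aryloxypropanoic acids to chroman-4-ones. Ring C closes in a 6-exo-trig mode, the arene carbon adding to the exocyclic acyl C=O. No new stereocentre is formed; C3 (R, from step 10) is a spectator, because no bond to it is made or broken and, with no base present, neither ketene formation nor enolisation should be opened at 0 °C. The step needs regioselectivity and chemoselectivity: the two ortho carbons of the 3,5-dibenzyloxy-4-methoxyphenoxy ring are equivalent by symmetry, so only one regioisomer can form. Each is ortho/ortho/para to three oxygen donors, so closure should be fast under conditions too mild to touch ring B (which could only close a four-membered ring) or the benzyl ethers.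

Step 13
Reactants: 20 (3R)-5,7-bis(benzyloxy)-3-[3-(benzyloxy)-4,5-dimethoxyphenyl]-6-methoxychroman-4-one
Product: 21 (3R)-5,7-dihydroxy-3-(3-hydroxy-4,5-dimethoxyphenyl)-6-methoxychroman-4-one
Conditions: H2 (1 atm), Pd/C, EtOAc, rt
Reagents that add atoms: none
Why: hydrogenolysis of the three benzyl aryl ethers under neutral conditions, which should leave C3 untouched and spare the C4 ketone, deactivated by its ortho/para oxygens and hydrogen-bonded to the liberated C5 hydroxyl.

Compound list
1 | 3-hydroxy-4,5-dimethoxybenzaldehyde | O=Cc1cc(O)c(OC)c(OC)c1 | starting material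
2 | 3-(benzyloxy)-4,5-dimethoxybenzaldehyde | O=Cc1cc(OCc2ccccc2)c(OC)c(OC)c1 | intermediate
3 | [3-(benzyloxy)-4,5-dimethoxyphenyl]acetonitrile | N#CCc1cc(OCc2ccccc2)c(OC)c(OC)c1 | intermediate
4 | [3-(benzyloxy)-4,5-dimethoxyphenyl]acetic acid | OC(=O)Cc1cc(OCc2ccccc2)c(OC)c(OC)c1 | intermediate
5 | (4S)-4-benzyl-1,3-oxazolidin-2-one | O=C1OC[C@H](Cc2ccccc2)N1 | starting material
6 | [3-(benzyloxy)-4,5-dimethoxyphenyl]acetic pivalic anhydride (not isolated) | CC(C)(C)C(=O)OC(=O)Cc1cc(OCc2ccccc2)c(OC)c(OC)c1 | intermediate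
7 | (4S)-4-benzyl-3-{[3-(benzyloxy)-4,5-dimethoxyphenyl]acetyl}-1,3-oxazolidin-2-one | O=C1OC[C@H](Cc2ccccc2)N1C(=O)Cc1cc(OCc2ccccc2)c(OC)c(OC)c1 | intermediate
8 | methyl 3,5-dihydroxy-4-methoxybenzoate | COC(=O)c1cc(O)c(OC)c(O)c1 | starting material
9 | methyl 3,5-bis(benzyloxy)-4-methoxybenzoate | COC(=O)c1cc(OCc2ccccc2)c(OC)c(OCc2ccccc2)c1 | intermediate
10 | [3,5-bis(benzyloxy)-4-methoxyphenyl]methanol | OCc1cc(OCc2ccccc2)c(OC)c(OCc2ccccc2)c1 | intermediate
11 | 3,5-bis(benzyloxy)-4-methoxybenzaldehyde | O=Cc1cc(OCc2ccccc2)c(OC)c(OCc2ccccc2)c1 | intermediate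
12 | 3,5-bis(benzyloxy)-4-methoxyphenyl formate (not isolated) | O=COc1cc(OCc2ccccc2)c(OC)c(OCc2ccccc2)c1 | intermediate
13 | 3,5-bis(benzyloxy)-4-methoxyphenol | Oc1cc(OCc2ccccc2)c(OC)c(OCc2ccccc2)c1 | intermediate
14 | [3,5-bis(benzyloxy)-4-methoxyphenoxy]methyl 2,2-dimethylpropanoate | CC(C)(C)C(=O)OCOc1cc(OCc2ccccc2)c(OC)c(OCc2ccccc2)c1 | intermediate
15 | trichlorotitanium (Z)-enolate of 7 (not isolated) | Cl[Ti](Cl)(Cl)O/C(=C\c1cc(OCc2ccccc2)c(OC)c(OC)c1)N1C(=O)OC[C@@H]1Cc1ccccc1 | intermediate
16 | (4S)-4-benzyl-3-{(2R)-3-[3,5-bis(benzyloxy)-4-methoxyphenoxy]-2-[3-(benzyloxy)-4,5-dimethoxyphenyl]propanoyl}-1,3-oxazolidin-2-one | O=C1OC[C@H](Cc2ccccc2)N1C(=O)[C@@H](COc1cc(OCc2ccccc2)c(OC)c(OCc2ccccc2)c1)c1cc(OC)c(OC)c(OCc2ccccc2)c1 | intermediate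
17 | (2R)-3-[3,5-bis(benzyloxy)-4-methoxyphenoxy]-2-[3-(benzyloxy)-4,5-dimethoxyphenyl]propaneperoxoic acid (not isolated) | OOC(=O)[C@@H](COc1cc(OCc2ccccc2)c(OC)c(OCc2ccccc2)c1)c1cc(OC)c(OC)c(OCc2ccccc2)c1 | intermediate
18 | (2R)-3-[3,5-bis(benzyloxy)-4-methoxyphenoxy]-2-[3-(benzyloxy)-4,5-dimethoxyphenyl]propanoic acid | OC(=O)[C@@H](COc1cc(OCc2ccccc2)c(OC)c(OCc2ccccc2)c1)c1cc(OC)c(OC)c(OCc2ccccc2)c1 | intermediate
19 | mixed anhydride of 18 and trifluoroacetic acid (not isolated) | O=C(OC(=O)C(F)(F)F)[C@@H](COc1cc(OCc2ccccc2)c(OC)c(OCc2ccccc2)c1)c1cc(OC)c(OC)c(OCc2ccccc2)c1 | intermediate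
20 | (3R)-5,7-bis(benzyloxy)-3-[3-(benzyloxy)-4,5-dimethoxyphenyl]-6-methoxychroman-4-one | COc1cc([C@@H]2COc3cc(OCc4ccccc4)c(OC)c(OCc4ccccc4)c3C2=O)cc(OCc2ccccc2)c1OC | intermediate
21 | (3R)-5,7-dihydroxy-3-(3-hydroxy-4,5-dimethoxyphenyl)-6-methoxychroman-4-one | COc1cc([C@@H]2COc3cc(O)c(OC)c(O)c3C2=O)cc(O)c1OC | target

Total step count: 13. Longest linear sequence: 9 steps (steps 5 to 13, from 8).

Steps most likely to fail

1. Step 10. The aryloxymethyl cation released from 14 may alkylate the electron-rich ring A of a second molecule faster than the stabilised α-aryl enolate captures it, or TiCl4 may begin chelation-assisted cleavage of benzyl ethers. Fallback: the fallback sets out from 7 and forms the two bonds in the opposite order. The same titanium enolate is hydroxymethylated with s-trioxane (TiCl4, i-Pr2NEt, CH2Cl2, 0 °C; then s-trioxane, TiCl4), which should give, with the same facial control, (4S)-4-benzyl-3-{(2R)-2-[3-(benzyloxy)-4,5-dimethoxyphenyl]-3-hydroxypropanoyl}-1,3-oxazolidin-2-one F1. Mitsunobu etherification of F1 with phenol 13 (PPh3, DIAD, toluene, 0 °C, where A(1,3) strain should slow α-deprotonation and hence dehydration) comes back to the route at 16.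

2. Step 12. Partial loss of configuration at C3 may occur through acid-catalysed enolisation of the product or ketene formation from 19 if cyclisation is slower than expected. Fallback: the fallback sets out from 20 of eroded enantiomeric purity and restores it by dynamic kinetic resolution. Noyori transfer hydrogenation with RuCl[(R,R)-TsDPEN](p-cymene) in HCO2H/Et3N, EtOAc, 40 °C, should racemise the unreacted ketone at C3 through its enol and reduce only the 3R enantiomer, giving cis-(3R,4R)-5,7-bis(benzyloxy)-3-[3-(benzyloxy)-4,5-dimethoxyphenyl]-6-methoxychroman-4-ol F2. Dess–Martin oxidation of F2 (NaHCO3, CH2Cl2, 0 °C) comes back to the route at 20.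

3. Step 11. β-Elimination of the aryloxide (E1cB) or epimerisation at C3 may compete under the basic peroxide conditions, or the hindered imide may be opened at the ring carbonyl. Fallback: the fallback sets out from 16 and removes the auxiliary reductively. LiBH4 (THF, 1 equiv H2O, 0 °C) should give (2S)-3-[3,5-bis(benzyloxy)-4-methoxyphenoxy]-2-[3-(benzyloxy)-4,5-dimethoxyphenyl]propan-1-ol F3, in which C3 is no longer α to a carbonyl. Oxidation of F3 with TEMPO (cat.) and PhI(OAc)2 in MeCN–H2O comes back to the route at 18.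

Further compounds
F1 | step 10 | (4S)-4-benzyl-3-{(2R)-2-[3-(benzyloxy)-4,5-dimethoxyphenyl]-3-hydroxypropanoyl}-1,3-oxazolidin-2-one | O=C1OC[C@H](Cc2ccccc2)N1C(=O)[C@@H](CO)c1cc(OC)c(OC)c(OCc2ccccc2)c1
F2 | step 12 | (3R,4R)-5,7-bis(benzyloxy)-3-[3-(benzyloxy)-4,5-dimethoxyphenyl]-6-methoxychroman-4-ol | O[C@@H]1[C@H](c2cc(OC)c(OC)c(OCc3ccccc3)c2)COc2cc(OCc3ccccc3)c(OC)c(OCc3ccccc3)c21
F3 | step 11 | (2S)-3-[3,5-bis(benzyloxy)-4-methoxyphenoxy]-2-[3-(benzyloxy)-4,5-dimethoxyphenyl]propan-1-ol | OC[C@@H](COc1cc(OCc2ccccc2)c(OC)c(OCc2ccccc2)c1)c1cc(OC)c(OC)c(OCc2ccccc2)c1
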